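I had 5 questions to answer, 4 shares and a ranking, and I first set down the flask they concern.

    2 reagent → homo dimer (k1 = 1.88 /M/s)
    reagent + first product → bis adduct + by-product (k2 = 0.0938 /M/s)
    starting material + reagent → other mono adduct + by-product (k3 = 1.03 /M/s)
    starting material + reagent → first product + by-product (k4 = 3.15 /M/s)
    reagent + other mono adduct → bis adduct + by-product (k5 = 5.41 /M/s)

| flask | starting material | reagent | time | remark |
|---|---|---|---|---|
| dawn | 0.0050 M | 1.80 equiv | 80 s | a closed flask charged with all of it at once and left for 80 s |
| noon | 0.0050 M (fed, over 64.0 s) | 1.80 equiv | 80 s | all but starting material at the start; starting material goes in evenly over 64.0 s, the run ends at 80 s |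
| spring | 0.0050 M | 1.80 equiv |  | a single well-mixed tank run continuously and read at steady state, 80 s in it on average |
| dusk | 0.0050 M | 1.80 equiv (fed, over 64.0 s) | 80 s | all but reagent at the start; reagent goes in evenly over 64.0 s, the run ends at 80 s |

- a doubled species enters its step squared and goes two at a time
- the stated concentrations are those of everything mixed, before any reaction; amounts are the same in each set-up
- the feed brings no volume worth counting
- run time (dawn): 80 s

* the set-up with the highest share of first product in all that became first product or bis adduct, at the outlet or at the end ("none" if the first two lie within 2 percentage points) (dawn / noon / spring / dusk / none)
* share of first product in all that became first product or bis adduct, at the outlet or at the end, dawn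
* share of first product in all that became first product or bis adduct, at the outlet or at the end, noon
* share of first product in all that became first product or bis adduct, at the outlet or at the end, spring
* share of first product in all that became first product or bis adduct, at the outlet or at the end, dusk

I wrote a for the fraction of the starting material left and n for the fraction present as other mono adduct. I dropped the step from first product to bis adduct, since the first product's half-life by it, 14 min, is longer than the 80 s run. Each reacting starting material then gave 0.754 first product and 0.246 other mono adduct, and bis adduct came from the other mono adduct, which competed with starting material for reagent.

The quantity I carried was the race ratio ρ, the constant of the other mono adduct with reagent over the summed constants of starting material with reagent: 1.29, a selectivity factor. Reagent cancels from that race, so in a closed flask charged at once n = 0.246(a − a^ρ)/(ρ − 1), and the share is 0.754(1 − a)/(1 − a − n).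

That solved both ends, and dawn had to join them. I let reagent decay as one second-order loss, with its starting fractional rate 0.0547 /s and starting material's rate over that 0.687. So a = (1 + rate × time)^−ratio, which gave 0.315 for dawn.

| a | n | first product | share |
|---|---|---|---|
| 1 | 0 | 0 | approaches 100% |
| 0.315 (dawn) | 0.0760 | 0.516 | 84.8% |
| 0 | 0 | 0.754 | 75.4% |

Reading down, the share fell as conversion rose. The middle row was my dawn estimate, and the bottom row was the floor. With the step from first product dropped, bis adduct took at most 0.246 of each reacted starting material, in a fed flask too, so I held noon above 75.4%. I did not reckon the conversions of the other set-ups, so my reckoning stopped there.

The forecast gave 84.3% for dawn, 88.6% for noon, 82.4% for spring and 85.5% for dusk, with noon best, holding that “the first-product share mainly tracks how far the starting material gets converted”. Its dawn was lower than mine.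

The simulation gave 84.4%, 88.7%, 82.3% and 85.5% in that order, with noon best.

Noon ended with 61% of its starting material left, and the closed-flask curve, applied to this fed flask with ρ at 1.29, gave a share of 91.6% from that fraction, against the simulated 88.7%. The neighbouring flask was noon with 0.0013 M of starting material, and it ended with 75.1% left. There the curve gave n = 0.0508 and a share of 94.7%. The simulation gave 4.89% other mono adduct and a share of 93.3%.

All constants are assumed; what happens was integrated by code.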